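Its constants were set for the occasion; the rest is arithmetic.

A one-step world turns starting material into target and stops. This flask goes on.

    starting material ⇌ other conformer (K1 = 3.14, k1 = 0.0277 s⁻¹)
    starting material → target (k2 = 0.0946 s⁻¹)
    other conformer → isomer of the product (k3 = 0.0595 s⁻¹)
    starting material + target → side product (k4 = 0.0758 L mol⁻¹ s⁻¹)

| flask | starting material | time | remark |
|---|---|---|---|
| south-east | 1.4 M | 2.5 min | a closed flask charged with all of it at once and left for 2.5 min |
| west | 1.4 M |  | a single well-mixed tank run continuously and read at steady state, 2.5 min in it on average |

- in percentages every species weighs as the starting material in it: one side product counts as two
- the stated concentrations are those of everything mixed, before any reaction; amounts are the same in each set-up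
- run time (south-east): 2.5 min

- the set-up with the highest share of target in all that became target or isomer of the product or side product, at the outlet or at the end ("none" if the first two lie within 2 percentage points) (south-east / west / none)
- share of target in all that became target or isomer of the product or side product, at the outlet or at the end, south-east
- share of target in all that became target or isomer of the product or side product, at the outlet or at the end, west

Which concentration should I watch? The level of target at which the step to side product removes it as fast as the step to target makes it. Both rates carry c(starting material), so it cancels, and the level is the ratio of the two constants. This is a selectivity factor in concentration units. Call it the ceiling, 1.25 M. The charge of 1.4 M lies above it.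

Does time matter in south-east? Hardly. The half-life by the step to target is 0.122 min and by the step to isomer 0.194 min, both far shorter than the run. So I count the south-east flask as finished.

What is the reckoning? Take k1 as the forward constant. Let x be the rate constant of the side step times the time integral of c(starting material). Then c(target) is the ceiling times (1 − exp(−x)). Target plus side product is the ceiling times x. Isomer is 0.255 of that. The balance counts side product 2 times. Expanding the exponential leaves a linear term plus a small correction, x squared over 2. One square root gives x = 0.699, and south-east comes to 44.8%.

Where is that weak? The dropped cubic term is 0.0569, and it pushes x up, so I commit to a shade above.

And the west tank? There c(target) is the ceiling times x/(1 + x). With the same x, roughly, and the charge counted as fully converted, that gives 36.7%. The gap of 8.1 percentage points exceeds the margin, so I choose south-east.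

The forecast also chooses south-east, with 46% for south-east and 37.2% for west. Of the south-east flask it says “conversion is essentially complete”. Its south-east share stands above mine.

South-east gives 46.0% and west 37.2%, so the answer is south-east. The south-east flask ends with 46.0% of its charge as target, which is 0.644 M, about half the ceiling. Now take the neighbour of south-east charged with 0.56 M, below the ceiling. The same root gives x = 0.317 and a share of 60.6%. That neighbour flask gives 61.1%.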